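Assumption: the stereocentre in the SMILES is read as (R) (the target is (R)-mallotolerin), 2-methylphloroglucinol is taken as a catalogue chemical, and which antipode of the chiral acid in step 3 gives the (R)-product must be settled by experiment (both are sold).

**Retrosynthetic overview**
1. Last C–C bond: the ArCH2Ar bridge, by Mannich / ortho-quinone-methide coupling of the ring-B ketone (electrophile after aminomethylation) with the ring-A allylic alcohol (nucleophile at its one free ring carbon).
2. Key bond: the carbinol C–O bond of the side chain, made together with the only stereocentre by an enantioselective singlet-oxygen ene reaction of the prenyl group (hydroperoxide, then O–O reduction).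
3. Ring-A precursor: phloroglucinol, C-butyrylation, then mono-C-prenylation. Ring-B precursor: 2-methylphloroglucinol, C-acetylation, then 4-O-methylation.
4. No ring is formed in the route: both benzene rings are bought, and no protecting groups are used.

**Route**

Step 1
Reactants: 1 phloroglucinol (benzene-1,3,5-triol)
Product: 2 1-(2,4,6-trihydroxyphenyl)butan-1-one (phlorbutyrophenone)
Conditions: butyryl chloride (1.05 equiv), AlCl3 (3.5 equiv), PhNO2, 0 → 65 °C; aq. HCl quench
Reagents that add atoms: butyryl chloride, CCCC(=O)Cl
Why: Friedel–Crafts C-acylation of a very electron-rich arene, in which the first chelated acyl group deactivates the ring so that mono-acylation dominates.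

Step 2
Reactants: 2 1-(2,4,6-trihydroxyphenyl)butan-1-one
Product: 3 1-[2,4,6-trihydroxy-3-(3-methylbut-2-en-1-yl)phenyl]butan-1-one
Conditions: prenyl bromide (1.0 equiv), 10% aq. KOH, 0 °C, 2 h; then H3O+
Reagents that add atoms: prenyl bromide (1-bromo-3-methylbut-2-ene), CC(C)=CCBr
Why: C-alkylation of the ambident phloroglucinolate, favoured over O-alkylation in water, at one of two equivalent free ring positions, so a single mono-prenyl regioisomer forms (phenolate C-prenylation).

Step 3
Reactants: 3 1-[2,4,6-trihydroxy-3-(3-methylbut-2-en-1-yl)phenyl]butan-1-one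
Product: 5 1-[2,4,6-trihydroxy-3-[(2R)-2-hydroxy-3-methylbut-3-en-1-yl]phenyl]butan-1-one, via (R)-allylic hydroperoxide 4 (not isolated)
Conditions: TRIP [3,3'-bis(2,4,6-triisopropylphenyl)-BINOL hydrogen phosphate] (1.0 equiv of whichever antipode gives the (R)-product, recovered), TPFPP [tetrakis(pentafluorophenyl)porphyrin] (1 mol %), O2 (1 atm), green LEDs, toluene, −78 °C; then PPh3 (1.2 equiv), −78 °C → rt
Reagents that add atoms: dioxygen, O=O
Why: Proposed new method: a chiral-phosphoric-acid-templated enantioselective Schenck ene reaction, in which the P=O of the acid accepts a hydrogen bond from the free, most acidic 4-OH flanking the prenyl group while its P–OH donates to the developing perepoxide oxygen, so that singlet oxygen is delivered to one π-face of the alkene inside the triisopropylphenyl pocket, the C–O bond forms at the CH carbon (setting the (R) centre) and the pendant oxygen takes H from the cis-methyl group (regiochemistry already favoured by the ortho-phenol steering effect), after which PPh3 reduces the O–O bond without touching the new C–O stereocentre; the closest known reactions are the racemic phenol-steered Schenck ene of ortho-prenylphenols, hydroxy-directed diastereoselective Schenck ene reactions and hydrogen-bond-template-controlled enantioselective singlet-oxygen oxygenations.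

Step 4
Reactants: 6 2-methylphloroglucinol (2-methylbenzene-1,3,5-triol)
Product: 7 1-(2,4,6-trihydroxy-3-methylphenyl)ethan-1-one
Conditions: AcCl (1.05 equiv), AlCl3 (3.5 equiv), PhNO2, 0 → 60 °C; aq. HCl quench
Reagents that add atoms: acetyl chloride, CC(=O)Cl
Why: Friedel–Crafts C-acylation at one of the two equivalent free ring positions, giving a single regioisomer.

Step 5
Reactants: 7 1-(2,4,6-trihydroxy-3-methylphenyl)ethan-1-one
Product: 8 1-(2,6-dihydroxy-4-methoxy-3-methylphenyl)ethan-1-one
Conditions: Me2SO4 (1.0 equiv), K2CO3 (1.0 equiv), acetone, rt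
Reagents that add atoms: dimethyl sulfate, COS(=O)(=O)OC
Why: Williamson O-methylation in which the 4-OH para to the acetyl group is the most acidic hydroxyl and the two ortho hydroxyls are deactivated by the chelating carbonyl, so one equivalent of electrophile goes to O-4.

Step 6
Reactants: 8 1-(2,6-dihydroxy-4-methoxy-3-methylphenyl)ethan-1-one; 5 1-[2,4,6-trihydroxy-3-[(2R)-2-hydroxy-3-methylbut-3-en-1-yl]phenyl]butan-1-one
Product: 10 (R)-mallotolerin (target; full name in the compound list), via Mannich base 9 (not isolated)
Conditions: CH2=NMe2+ I− (1.0 equiv), NaOAc (1.1 equiv), MeCN, rt, 2 h; then 5 (1.0 equiv), 80 °C, N2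
Reagents that add atoms: Eschenmoser's salt (N,N-dimethylmethyleneiminium iodide), C[N+](C)=C.[I-]
Why: Mannich aminomethylation at the single free ring carbon of 8, then thermal loss of dimethylamine to an ortho-quinone methide that is C-alkylated by the single free, strongly nucleophilic ring carbon of 5 (Friedel–Crafts-type conjugate addition), with the carbinol stereocentre a spectator under these near-neutral conditions.

**Compound list**
1 | phloroglucinol (benzene-1,3,5-triol) | Oc1cc(O)cc(O)c1 | starting material
2 | 1-(2,4,6-trihydroxyphenyl)butan-1-one | CCCC(=O)c1c(O)cc(O)cc1O | intermediate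
3 | 1-[2,4,6-trihydroxy-3-(3-methylbut-2-en-1-yl)phenyl]butan-1-one | CCCC(=O)c1c(O)cc(O)c(CC=C(C)C)c1O | intermediate
4 | 1-[3-[(2R)-2-hydroperoxy-3-methylbut-3-en-1-yl]-2,4,6-trihydroxyphenyl]butan-1-one | C=C(C)[C@H](OO)Cc1c(O)cc(O)c(C(=O)CCC)c1O | intermediate (not isolated)
5 | 1-[2,4,6-trihydroxy-3-[(2R)-2-hydroxy-3-methylbut-3-en-1-yl]phenyl]butan-1-one | C=C(C)[C@H](O)Cc1c(O)cc(O)c(C(=O)CCC)c1O | intermediate
6 | 2-methylphloroglucinol (2-methylbenzene-1,3,5-triol) | Cc1c(O)cc(O)cc1O | starting material
7 | 1-(2,4,6-trihydroxy-3-methylphenyl)ethan-1-one | CC(=O)c1c(O)cc(O)c(C)c1O | intermediate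
8 | 1-(2,6-dihydroxy-4-methoxy-3-methylphenyl)ethan-1-one | CC(=O)c1c(O)cc(OC)c(C)c1O | intermediate
9 | 1-[3-[(dimethylamino)methyl]-2,6-dihydroxy-4-methoxy-5-methylphenyl]ethan-1-one | CC(=O)c1c(O)c(CN(C)C)c(OC)c(C)c1O | intermediate (not isolated)
10 | 1-[3-[(3-acetyl-2,4-dihydroxy-6-methoxy-5-methylphenyl)methyl]-2,4,6-trihydroxy-5-[(2R)-2-hydroxy-3-methylbut-3-en-1-yl]phenyl]butan-1-one, (R)-mallotolerin | C=C(C)[C@H](O)Cc1c(O)c(Cc2c(O)c(C(C)=O)c(O)c(C)c2OC)c(O)c(C(=O)CCC)c1O | target

**Step count and risks**
Total steps: 6. Longest linear sequence: 4 (steps 1, 2, 3, 6); the ring-B branch is 3 steps (4, 5, 6).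

Steps most likely to fail:

Step 3 (proposed new method). The ene step has almost no enthalpic barrier, so substrate not bound to the acid reacts equally fast and erodes ee; this is why a full equivalent of recoverable acid is specified. The achiral tertiary hydroperoxide regioisomer and ring oxidation are further losses. The fallback uses known chemistry, sets out from 3 and comes back at 5. Conventional non-selective photooxygenation (TPP, O2, visible light, CH2Cl2, 0 °C) gives the racemic allylic hydroperoxide F1. Reduction with PPh3 in the same flask gives the racemic allylic alcohol F2. Preparative chiral-phase SFC (amylose-type stationary phase) then separates (R)-alcohol 5 from the (S)-alcohol F3, which is discarded.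

Step 6 (one-pot unsymmetrical bridge formation). Incomplete aminomethylation of 8 would leave iminium salt that aminomethylates 5 and leads to ring-A homodimer, and the quinone methide can scramble at 80 °C. The fallback sets out from 5 and comes back at 10 with the roles reversed and the Mannich base isolated. Compound 5 is aminomethylated at its only free ring carbon (40% aq. Me2NH, 37% aq. HCHO, EtOH, rt) to give the ring-A Mannich base F4, collected by precipitation. Heating F4 with ketone 8 in dioxane at 100 °C generates the ring-A ortho-quinone methide, which 8 traps at its single free position to give 10.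

Step 2 (mono-C-prenylation). Di-prenylation, O-prenylation and geminal dialkylation limit the yield. The fallback sets out from 2 and comes back at 3 by an O-alkylation / sigmatropic route. Pd(PPh3)4-catalysed reaction of 2 with methyl 2-methylbut-3-en-2-yl carbonate (THF, 0 °C) etherifies the most acidic 4-OH to give the 1,1-dimethylallyl ether F5. Aromatic Claisen rearrangement of F5 (Eu(fod)3, CHCl3, 60 °C, or PhNEt2, 180 °C) moves the allyl unit, with inversion, to either of the two equivalent ortho carbons and gives the prenyl ketone 3.

**Further compounds**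
F1 | step 3 | racemic 1-[3-(2-hydroperoxy-3-methylbut-3-en-1-yl)-2,4,6-trihydroxyphenyl]butan-1-one | C=C(C)C(OO)Cc1c(O)cc(O)c(C(=O)CCC)c1O
F2 | step 3 | racemic 1-[2,4,6-trihydroxy-3-(2-hydroxy-3-methylbut-3-en-1-yl)phenyl]butan-1-one | C=C(C)C(O)Cc1c(O)cc(O)c(C(=O)CCC)c1O
F3 | step 3 | 1-[2,4,6-trihydroxy-3-[(2S)-2-hydroxy-3-methylbut-3-en-1-yl]phenyl]butan-1-one | C=C(C)[C@@H](O)Cc1c(O)cc(O)c(C(=O)CCC)c1O
F4 | step 6 | 1-[3-[(dimethylamino)methyl]-2,4,6-trihydroxy-5-[(2R)-2-hydroxy-3-methylbut-3-en-1-yl]phenyl]butan-1-one | C=C(C)[C@H](O)Cc1c(O)c(CN(C)C)c(O)c(C(=O)CCC)c1O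
F5 | step 2 | 1-[2,6-dihydroxy-4-[(2-methylbut-3-en-2-yl)oxy]phenyl]butan-1-one | CCCC(=O)c1c(O)cc(OC(C)(C)C=C)cc1O
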